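## The problem

Maackiaflavanone A (21) is a (2S)-flavanone. Ring A (C4a–C8a) carries OH at C5, OMe at C7 and a prenyl group at C8; ring C (O1, C2, C3, C4) holds the only stereocenter, C2; ring B (C1'–C6') carries OH at C2' and is fused across C4'(O)–C5'(C) to a 2,2-dimethyl-2H-pyran (ring D) in the linear sense. C2 is bound to O1, lies β to the C4 carbonyl and is benzylic to a ring with oxygen both ortho (O2') and para (O4'), so it is erased by base (retro-oxa-Michael opening to the 2'-hydroxychalcone) and by acid (ionisation of C2–O1). No second stereocenter can control it, so C2 has to be set by a catalyst, late, and under near-neutral conditions. Ring A poses a regiochemical problem: prenyl must sit at C8 and not C6, yet in every open-chain precursor (acetophenone or chalcone) both phenolic oxygens ortho to the acyl carbon can close ring C, which turns one C-prenyl compound into 6- and 8-prenyl flavanones. Rings B/D pose a second one: the pyran carbon must be attached at C5', para to O2', whereas resorcinols take up C5 units at the carbon between the two oxygens (C3') and give the angular pyran. The prenyl and chromene double bonds rule out hydrogenolysis, strong electrophiles and hot strong acid, and the phenolic oxygens must end up differentiated (O5 and O2' free, O7 methylated). The feature used here is that C2 is both the atom that carries ring B (bond C2–C1') and the β-carbon of the C4 carbonyl, while C3 is an unsubstituted CH2; at the C2=C3 oxidation level ring C is therefore the pyranone of a chromone with an unsubstituted, prochiral β-CH, and one enantioselective conjugate arylation can make C2–C1', set C2 and join the two halves. A second feature serves the run-up: in ring A, C6 is the only free carbon ortho to O5 and C8 is para to O5, so once ring C is closed a prenyl group placed on O5 can only travel O5 → C6 → C8.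

## Retrosynthesis

**21 ⇒ 20.** Only the O2'–CH2OMe bond is cut. O2' needs a mask that survives organolithium chemistry and aqueous rhodium catalysis and leaves under mild acid, without base or hydrogen. The methoxymethyl ether 20 is the only protected compound that carries the stereocenter, and one mild step separates it from 21.

**20 ⇒ 8 + 19 (key disconnection, C2–C1').** The neighbouring cuts are weaker. O1–C2 leads to a chalcone, with its reversible cyclisation and the ambiguity of which ring-A oxygen closes. C2–C3 or C3–C4 leave the stereocenter unsolved. C2–H leads to a flavone whose reduction must distinguish three C=C bonds. Cutting C2–C1' gives two flat, achiral, regiochemically finished halves of similar size: chromone 8 (rings A/C with every ring-A substituent in place) and boronic acid 19 (rings B/D). The forward reaction must add the aryl group 1,4 to the chromone with catalyst-controlled facial selectivity at neutral pH. It must accept an ortho-alkoxy, electron-rich aryl donor, a free chelated 5-OH and two spectator alkenes.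

**8 ⇒ 5 ⇒ 3 (C8–prenyl bond, reconnected to O5).** Direct C-prenylation of a 5,7-dioxygenated chromone does not distinguish C6 from C8. Cutting the C8–CH2 bond and re-attaching the prenyl group to O5 gives ether 5, made by simple O-alkylation of the single phenol of 3. The forward reaction is a Claisen/Cope relay (O5 → C6 → C8). Its regiochemical outcome is dictated by ring A, and it returns the free 5-OH, so O5 needs no protecting group. The relay runs before any stereocenter exists.

**3 ⇒ 1 (O1–C2 and C2–C3 of the pyranone).** Chromone 3 is opened to the acetophenone 1 plus a one-carbon unit (C2). The two hydroxyl groups of 1 are equivalent, so ring closure cannot give a regioisomer. The closure itself desymmetrises ring A and makes O5 unique for the relay above.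

**19 ⇒ 16 ⇒ 12 ⇒ 9 + 10.** The C–B bond of 19 is traced to the C–Br bond of 16. The C3''=C4'' double bond of 16 is traced through alcohol 14 and MOM ether 13 to the ketone of chromanone 12. Ring D of 12 is cut at its aryl–acyl bond and its aryl ether bond, giving 4-bromoresorcinol 9 and 3-methylbut-2-enoic acid 10. This order has two advantages. The pyran C–C bond is made by Friedel–Crafts acylation para to one oxygen (the linear pattern) and not between the two oxygens. The bromine that marks the future C1' comes with the starting material instead of from a late, regiochemically uncertain halogenation.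

## Roads not taken

**Alternative 1:** (the obvious one) cut O1–C2 and C2–C3. The forward route is a Claisen–Schmidt condensation of acetophenone A1 with aldehyde A2 to chalcone A3, a catalytic enantioselective intramolecular oxa-Michael addition, and removal of two MOM groups. The chosen plan is better for three reasons. In A1 the two chelated phenols flanking the acyl group must be told apart (free next to the prenyl group, protected on the other side), which is the very regiochemical problem the chosen route avoids by closing ring C on symmetric 1. Cyclisation of an unactivated 2'-hydroxychalcone is a reversible, weakly organised process; dependable enantioselective versions need an extra activating ester at C3 that has to be put on and taken off. Finally, more operations would follow the creation of the labile stereocenter.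

**Alternative 2:** cut O1–C2 intermolecularly and C4–C4a. The forward route is an iridium-catalysed enantioselective allylic etherification of a ring-A phenoxide with a ring-B cinnamyl carbonate to the branched ether A4, hydroboration/oxidation of the vinyl group to acid A5, and intramolecular Friedel–Crafts acylation to close ring C. The chosen plan is better because here three operations follow the stereo-defining step. The acylation needs acid under which the doubly activated benzylic C2–O1 bond ionises or the β-aryloxy acid eliminates. Ortho-substituted, electron-rich cinnamyl partners are the ones that lose branched selectivity and configuration by re-ionisation. O5 would also have to travel as a methyl ether and be unmasked selectively at the end beside a prenyl group.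

**Alternative 3:** cut O1–C2 and C4–C4a after recognising that C2, C3, C4, ring B, O2' and ring D together are the skeleton of the linear pyranocoumarin xanthyletin A6. The target is a formal isomer of the adduct of A6 and phenol A7, with no atom lost. The forward route is oxa-Michael addition of A7 to C4 of A6 to give aryloxy-dihydrocoumarin A8, then transfer of the lactone acyl carbon from O2' to C4a (a Fries-type ring switch that frees the 2'-OH). The chosen plan is better because addition of a phenol oxygen to a coumarin is uphill and reversible (A8 reverts by E1cB), and no catalyst control of the new center is available. Under the acids that would drive the acyl shift, phloroglucinol-type rings attack coumarin C4 through carbon. If the acyl shift comes first, the problem collapses into the chalcone cyclisation of Alternative 1. A7 again has two hydroxyl groups to distinguish.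

Key step: step 9

Assumption: the (S)-configured biaryl bisphosphine is taken to deliver the aryl group to the face of the chromone C2=C3 bond that gives (2S), as (S)-biaryl bisphosphines do with six-membered cyclic enones of the same shape; if the sense proves opposite, the (R)-ligand is used.

## Steps

Step 1
Reactants: 1 2',6'-dihydroxy-4'-methoxyacetophenone
Product: 3 5-hydroxy-7-methoxy-4H-chromen-4-one, via enaminone 2 (not isolated)
Conditions: DMF-DMA (2.5 equiv), PhMe, 90 °C; evaporate; conc. HCl, CH2Cl2, 40 °C
Reagents that add atoms: N,N-dimethylformamide dimethyl acetal, COC(OC)N(C)C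
Why: Enaminone formation at the methyl ketone followed by acid-promoted addition–elimination (loss of Me2NH) is the standard chromone synthesis; the two OH groups of 1 are equivalent, so only one chromone can form and the remaining OH becomes the unique O5.

Step 2
Reactants: 3 5-hydroxy-7-methoxy-4H-chromen-4-one; 4 1-bromo-3-methylbut-2-ene (prenyl bromide)
Product: 5 7-methoxy-5-[(3-methylbut-2-en-1-yl)oxy]-4H-chromen-4-one
Conditions: K2CO3, DMF, 60 °C
Reagents that add atoms: none
Why: Williamson etherification of the only phenol; the chelated 5-OH needs carbonate in warm polar aprotic solvent, which also favours O- over C-alkylation.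

Step 3
Reactants: 5 7-methoxy-5-[(3-methylbut-2-en-1-yl)oxy]-4H-chromen-4-one
Product: 8 5-hydroxy-7-methoxy-8-(3-methylbut-2-en-1-yl)-4H-chromen-4-one, via ortho-dienone 6 (not isolated), via para-dienone 7 (not isolated)
Conditions: Eu(fod)3 (10 mol %), NaHCO3, PhCl, 85 °C
Reagents that add atoms: none
Why: Lewis-acid-accelerated aromatic Claisen rearrangement (O5 → C6, inverted allyl) followed by Cope rearrangement (C6 → C8, allyl inverted back) and enolisation, i.e. a para-Claisen–Cope relay known for 5-prenyloxy-4H-chromen-4-ones; C6 is the only free ortho carbon of O5 and C8 its para carbon, so the un-inverted prenyl group can only arrive at C8, and the europium chelate between O4 and O5 lets the first shift run at a temperature where dienone 6 undergoes the Cope shift instead of enolising.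

Step 4
Reactants: 9 4-bromobenzene-1,3-diol (4-bromoresorcinol); 10 3-methylbut-2-enoic acid
Product: 12 6-bromo-7-hydroxy-2,2-dimethylchroman-4-one, via aryl enone 11 (not isolated)
Conditions: Eaton's reagent (P2O5 in MeSO3H), 70 °C
Reagents that add atoms: none
Why: Tandem Friedel–Crafts acylation/oxa-Michael addition; acylation goes to C6 of 9 (ortho to one OH, para to the other, the only unhindered activated carbon), and closure by the ortho OH puts the ring oxygen para to bromine, which is the linear B/D pattern of the target.

Step 5
Reactants: 12 6-bromo-7-hydroxy-2,2-dimethylchroman-4-one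
Product: 13 6-bromo-7-(methoxymethoxy)-2,2-dimethylchroman-4-one
Conditions: MOMCl, i-Pr2NEt, CH2Cl2, 0 °C → rt
Reagents that add atoms: chloromethyl methyl ether, COCCl
Why: O-alkylation of the acidic 7-OH (para to the carbonyl); the MOM ether survives hydride, amine base, organolithium and aqueous rhodium catalysis, stabilises the later ortho-lithium by chelation and is removable with mild acid.

Step 6
Reactants: 13 6-bromo-7-(methoxymethoxy)-2,2-dimethylchroman-4-one
Product: 14 6-bromo-7-(methoxymethoxy)-2,2-dimethylchroman-4-ol (racemic)
Conditions: NaBH4, MeOH/THF, 0 °C → rt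
Reagents that add atoms: none
Why: Borohydride 1,2-reduction of the aryl ketone; the new C4 center is racemic and is destroyed in step 7.

Step 7
Reactants: 14 6-bromo-7-(methoxymethoxy)-2,2-dimethylchroman-4-ol
Product: 16 6-bromo-7-(methoxymethoxy)-2,2-dimethyl-2H-chromene, via mesylate 15 (not isolated)
Conditions: MsCl, Et3N (3 equiv), CH2Cl2, 0 → 40 °C
Reagents that add atoms: none
Why: Mesylation and elimination of the benzylic mesylate, whose ionisation is assisted by the para OMOM oxygen, gives the conjugated chromene under basic conditions that spare the MOM ether and avoid acid-induced chromene dimerisation.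

Step 8
Reactants: 16 6-bromo-7-(methoxymethoxy)-2,2-dimethyl-2H-chromene
Product: 19 [7-(methoxymethoxy)-2,2-dimethyl-2H-chromen-6-yl]boronic acid, via aryllithium 17 (not isolated), via lithium triisopropoxyborate 18 (not isolated)
Conditions: n-BuLi, THF, −78 °C; B(Oi-Pr)3, −78 °C → rt; dilute HCl to pH 5, 0 °C
Reagents that add atoms: triisopropyl borate, CC(C)OB(OC(C)C)OC(C)C; water, O
Why: Bromine–lithium exchange at −78 °C is faster than any deprotonation and the aryllithium is held by the ortho MOM oxygen; borate formation and mild hydrolysis is the standard lithiation–borylation sequence.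

Step 9
Reactants: 8 5-hydroxy-7-methoxy-8-(3-methylbut-2-en-1-yl)-4H-chromen-4-one; 19 [7-(methoxymethoxy)-2,2-dimethyl-2H-chromen-6-yl]boronic acid
Product: 20 (2S)-5-hydroxy-7-methoxy-2-[7-(methoxymethoxy)-2,2-dimethyl-2H-chromen-6-yl]-8-(3-methylbut-2-en-1-yl)-2,3-dihydro-4H-chromen-4-one
Conditions: [Rh(OH)((S)-MeO-F12-BIPHEP)]2 (3 mol % Rh, pre-formed from [Rh(OH)(cod)]2 and a slight excess of ligand), 19 (2.5 equiv), PhMe/H2O 10:1, 35 °C
Reagents that add atoms: none
Why: Transmetalation of 19 to the hydroxo-rhodium(I) bisphosphine complex gives an aryl–rhodium species, the C2=C3 bond of 8 inserts to give an oxa-π-allyl rhodium enolate, and water protonates it to release 20 and regenerate Rh–OH. The closest known reaction type is the rhodium/chiral bisphosphine-catalysed asymmetric 1,4-addition of arylboronic acids to chromones to give flavanones (Hayashi–Miyaura reaction). No ring is closed; the step joins the finished ring systems A/C and B/D through the C2–C1' bond. The new stereocenter C2 is controlled by the ligand alone, since both partners are achiral: the (S)-biaryl bisphosphine blocks one face of the rhodium-bound enone so that the aryl group migrates to the face that gives (2S). The step needs 1,4- over 1,2-addition, which the hydrogen-bonded, poorly electrophilic C4 carbonyl and the toluene/water medium favour. It needs reaction at the enone only, and the trisubstituted prenyl and the chromene double bonds do not insert into aryl–rhodium at this temperature. It needs insertion to outrun protodeboronation, for which the electron-poor ligand and the excess of 19 are chosen. The base-free, neutral medium also protects the product, because the rhodium enolate is protonated faster than it can expel the O1 aryloxide and reopen ring C.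

Step 10
Reactants: 20 (2S)-5-hydroxy-7-methoxy-2-[7-(methoxymethoxy)-2,2-dimethyl-2H-chromen-6-yl]-8-(3-methylbut-2-en-1-yl)-2,3-dihydro-4H-chromen-4-one
Product: 21 maackiaflavanone A, (2S)-5-hydroxy-2-(7-hydroxy-2,2-dimethyl-2H-chromen-6-yl)-7-methoxy-8-(3-methylbut-2-en-1-yl)-2,3-dihydro-4H-chromen-4-one
Conditions: HCl (1.25 M in MeOH, 0.3 equiv), MeOH/THF, 25–40 °C
Reagents that add atoms: none
Why: Acid-catalysed transacetalisation of the aryl MOM ether to methanol; catalytic anhydrous acid at or below 40 °C is chosen to stay below the threshold for C2–O1 ionisation and for addition to the prenyl double bond, and no base is present, so C2 should keep its configuration.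

## Compound list

1 | 2',6'-dihydroxy-4'-methoxyacetophenone | CC(=O)c1c(O)cc(OC)cc1O | starting material
2 | (E)-3-(dimethylamino)-1-(2,6-dihydroxy-4-methoxyphenyl)prop-2-en-1-one (enaminone, formed in the flask) | CN(C)/C=C/C(=O)c1c(O)cc(OC)cc1O | intermediate
3 | 5-hydroxy-7-methoxy-4H-chromen-4-one | COc1cc(O)c2c(=O)ccoc2c1 | intermediate
4 | 1-bromo-3-methylbut-2-ene (prenyl bromide) | CC(C)=CCBr | starting material
5 | 7-methoxy-5-[(3-methylbut-2-en-1-yl)oxy]-4H-chromen-4-one | COc1cc(OCC=C(C)C)c2c(=O)ccoc2c1 | intermediate
6 | 7-methoxy-6-(2-methylbut-3-en-2-yl)-4H-chromene-4,5(6H)-dione (ortho-dienone, racemic, formed in the flask) | O=C1C(C(C)(C)C=C)C(OC)=CC2=C1C(=O)C=CO2 | intermediate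
7 | 7-methoxy-8-(3-methylbut-2-en-1-yl)-4H-chromene-4,5(8H)-dione (para-dienone, racemic, formed in the flask) | O=C1C=C(OC)C(CC=C(C)C)C2=C1C(=O)C=CO2 | intermediate
8 | 5-hydroxy-7-methoxy-8-(3-methylbut-2-en-1-yl)-4H-chromen-4-one | COc1cc(O)c2c(=O)ccoc2c1CC=C(C)C | intermediate
9 | 4-bromobenzene-1,3-diol (4-bromoresorcinol) | Oc1ccc(Br)c(O)c1 | starting material
10 | 3-methylbut-2-enoic acid | CC(C)=CC(=O)O | starting material
11 | 1-(5-bromo-2,4-dihydroxyphenyl)-3-methylbut-2-en-1-one (aryl enone, formed in the flask) | CC(C)=CC(=O)c1cc(Br)c(O)cc1O | intermediate
12 | 6-bromo-7-hydroxy-2,2-dimethylchroman-4-one | CC1(C)CC(=O)c2cc(Br)c(O)cc2O1 | intermediate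
13 | 6-bromo-7-(methoxymethoxy)-2,2-dimethylchroman-4-one | COCOc1cc2OC(C)(C)CC(=O)c2cc1Br | intermediate
14 | 6-bromo-7-(methoxymethoxy)-2,2-dimethylchroman-4-ol (racemic) | COCOc1cc2OC(C)(C)CC(O)c2cc1Br | intermediate
15 | 6-bromo-7-(methoxymethoxy)-2,2-dimethylchroman-4-yl methanesulfonate (racemic, formed in the flask) | COCOc1cc2OC(C)(C)CC(OS(C)(=O)=O)c2cc1Br | intermediate
16 | 6-bromo-7-(methoxymethoxy)-2,2-dimethyl-2H-chromene | COCOc1cc2OC(C)(C)C=Cc2cc1Br | intermediate
17 | [7-(methoxymethoxy)-2,2-dimethyl-2H-chromen-6-yl]lithium (formed in the flask) | COCOc1cc2OC(C)(C)C=Cc2cc1[Li] | intermediate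
18 | lithium triisopropoxy[7-(methoxymethoxy)-2,2-dimethyl-2H-chromen-6-yl]borate (formed in the flask) | [Li+].COCOc1cc2OC(C)(C)C=Cc2cc1[B-](OC(C)C)(OC(C)C)OC(C)C | intermediate
19 | [7-(methoxymethoxy)-2,2-dimethyl-2H-chromen-6-yl]boronic acid | COCOc1cc2OC(C)(C)C=Cc2cc1B(O)O | intermediate
20 | (2S)-5-hydroxy-7-methoxy-2-[7-(methoxymethoxy)-2,2-dimethyl-2H-chromen-6-yl]-8-(3-methylbut-2-en-1-yl)-2,3-dihydro-4H-chromen-4-one | COc1cc(O)c2c(c1CC=C(C)C)O[C@H](c1cc3c(cc1OCOC)OC(C)(C)C=C3)CC2=O | intermediate
21 | maackiaflavanone A, (2S)-5-hydroxy-2-(7-hydroxy-2,2-dimethyl-2H-chromen-6-yl)-7-methoxy-8-(3-methylbut-2-en-1-yl)-2,3-dihydro-4H-chromen-4-one | COc1cc(O)c2c(c1CC=C(C)C)O[C@H](c1cc3c(cc1O)OC(C)(C)C=C3)CC2=O | target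

## Step count and least certain steps

Total step count: 10. Longest linear sequence: 7 steps (steps 4–10, from 9 and 10); the ring-A branch (steps 1–3) joins at step 9.

**Step 9 (key step).** The most likely failure is protodeboronation of the electron-rich, ortho-alkoxy boronic acid outrunning transmetalation and insertion into an electron-rich, 8-substituted chromone. Configuration could also be eroded, either by incomplete facial discrimination of the ortho-substituted aryl group or by β-aryloxide elimination from the rhodium enolate and racemic re-closure of ring C. The fallback gives up catalyst control in the bond-forming event and secures the configuration by kinetic resolution. It sets out from 8 and 19, which are joined with the ligand-free and most active catalyst [Rh(OH)(cod)]2 in dioxane/water to give the racemic flavanone F1. F1 is then subjected to asymmetric transfer hydrogenation (Cp*RhCl[(R,R)-TsDPEN], HCO2H/Et3N), with the catalyst enantiomer chosen so that the (2R)-ketone is reduced faster (expected to be the (R,R) series, to be confirmed). The (2R)-enantiomer is converted into the cis-flavan-4-ol F2 and separated. The unreduced (2S)-ketone is 20, where the route is rejoined.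

**Step 3.** The relay may stop after the first sigmatropic shift: enolisation of ortho-dienone 6 can compete with the Cope shift and leave a reverse-prenyl group at C6, or the Lewis acid may cleave the prenyl ether. The fallback moves the relay to the flavanone, the substrate class with the closest precedent for it, and lets the prenyl ether serve as protecting group for O5 in the arylation. It sets out from 5, which is arylated with 19 under the conditions of step 9 to give the (2S)-5-prenyloxyflavanone F3. Europium-catalysed Claisen–Cope rearrangement of F3 gives 20, where the route is rejoined.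

**Step 10.** Acid may cause partial loss of configuration at C2, through ionisation of C2–O1 assisted by O2' and O4' or through reversible ring opening, and slow Markovnikov addition of methanol to the prenyl double bond. The fallback removes the protecting group from the plan, so that the stereocenter is formed in the last step. It sets out from 12, which is reduced with NaBH4 to the diol F4 and dehydrated with catalytic acid to the bromochromenol F5. F5 is converted through its O,C-dianion (n-BuLi, 2.2 equiv, then B(Oi-Pr)3) into the hydroxyboronic acid F6. F6 is added to 8 under the conditions of step 9 and gives 21 directly.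

**Step 8.** Protodeboronation during hydrolytic work-up and isolation, and formation of boroxine mixtures of uncertain stoichiometry, are the likely problems. The fallback avoids the organolithium and the free boronic acid. It sets out from 16, which undergoes Miyaura borylation (B2pin2, Pd(dppf)Cl2, KOAc, dioxane, 85 °C) to the pinacol boronate F7. F7 is used in step 9 in place of 19, with a substoichiometric amount of aqueous K3PO4 to assist transmetalation, and the route is rejoined at 20.

**Step 4.** Acid-promoted migration or loss of bromine from the electron-rich ring, and competing closure to the isomeric 4,4-dimethylchroman-2-one, may lower the efficiency. The fallback introduces bromine after the annulation. It sets out from 10, which is condensed with resorcinol in Eaton's reagent to the chromanone F8. Bromination of F8 with NBS in MeCN at 0 °C is expected at C6, which is para to the ring oxygen, ortho to the OH and less hindered than C8, and gives 12, where the route is rejoined.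

## Further compounds

F1 | step 9 | racemic 5-hydroxy-7-methoxy-2-[7-(methoxymethoxy)-2,2-dimethyl-2H-chromen-6-yl]-8-(3-methylbut-2-en-1-yl)-2,3-dihydro-4H-chromen-4-one | COc1cc(O)c2c(c1CC=C(C)C)OC(c1cc3c(cc1OCOC)OC(C)(C)C=C3)CC2=O
F2 | step 9 | (2R,4R)-7-methoxy-2-[7-(methoxymethoxy)-2,2-dimethyl-2H-chromen-6-yl]-8-(3-methylbut-2-en-1-yl)chromane-4,5-diol (cis-flavan-4-ol) | COc1cc(O)c2c(c1CC=C(C)C)O[C@@H](c1cc3c(cc1OCOC)OC(C)(C)C=C3)C[C@H]2O
F3 | step 3 | (2S)-7-methoxy-2-[7-(methoxymethoxy)-2,2-dimethyl-2H-chromen-6-yl]-5-[(3-methylbut-2-en-1-yl)oxy]-2,3-dihydro-4H-chromen-4-one | COc1cc(OCC=C(C)C)c2c(c1)O[C@H](c1cc3c(cc1OCOC)OC(C)(C)C=C3)CC2=O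
F4 | step 10 | 6-bromo-2,2-dimethylchromane-4,7-diol (racemic) | CC1(C)CC(O)c2cc(Br)c(O)cc2O1
F5 | step 10 | 6-bromo-2,2-dimethyl-2H-chromen-7-ol | CC1(C)C=Cc2cc(Br)c(O)cc2O1
F6 | step 10 | (7-hydroxy-2,2-dimethyl-2H-chromen-6-yl)boronic acid | CC1(C)C=Cc2cc(B(O)O)c(O)cc2O1
F7 | step 8 | 2-[7-(methoxymethoxy)-2,2-dimethyl-2H-chromen-6-yl]-4,4,5,5-tetramethyl-1,3,2-dioxaborolane | COCOc1cc2OC(C)(C)C=Cc2cc1B1OC(C)(C)C(C)(C)O1
F8 | step 4 | 7-hydroxy-2,2-dimethylchroman-4-one | CC1(C)CC(=O)c2ccc(O)cc2O1
A1 | alternative 1 | 1-[2-hydroxy-4-methoxy-6-(methoxymethoxy)-3-(3-methylbut-2-en-1-yl)phenyl]ethan-1-one | CC(=O)c1c(O)c(CC=C(C)C)c(OC)cc1OCOC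
A2 | alternative 1 | 7-(methoxymethoxy)-2,2-dimethyl-2H-chromene-6-carbaldehyde | COCOc1cc2OC(C)(C)C=Cc2cc1C=O
A3 | alternative 1 | (E)-1-[2-hydroxy-4-methoxy-6-(methoxymethoxy)-3-(3-methylbut-2-en-1-yl)phenyl]-3-[7-(methoxymethoxy)-2,2-dimethyl-2H-chromen-6-yl]prop-2-en-1-one | COc1cc(OCOC)c(C(=O)/C=C/c2cc3C=CC(C)(C)Oc3cc2OCOC)c(O)c1CC=C(C)C
A4 | alternative 2 | 6-[(1S)-1-[3,5-dimethoxy-2-(3-methylbut-2-en-1-yl)phenoxy]prop-2-en-1-yl]-7-(methoxymethoxy)-2,2-dimethyl-2H-chromene | COc1cc(OC)c(CC=C(C)C)c(O[C@H](c2cc3C=CC(C)(C)Oc3cc2OCOC)C=C)c1
A5 | alternative 2 | (3S)-3-[3,5-dimethoxy-2-(3-methylbut-2-en-1-yl)phenoxy]-3-[7-(methoxymethoxy)-2,2-dimethyl-2H-chromen-6-yl]propanoic acid | COc1cc(OC)c(CC=C(C)C)c(O[C@H](c2cc3C=CC(C)(C)Oc3cc2OCOC)CC(=O)O)c1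
A6 | alternative 3 | xanthyletin, 8,8-dimethyl-2H,8H-pyrano[3,2-g]chromen-2-one | CC1(C)C=Cc2cc3ccc(=O)oc3cc2O1
A7 | alternative 3 | 5-methoxy-4-(3-methylbut-2-en-1-yl)benzene-1,3-diol | COc1cc(O)cc(O)c1CC=C(C)C
A8 | alternative 3 | (4S)-4-[5-hydroxy-3-methoxy-2-(3-methylbut-2-en-1-yl)phenoxy]-8,8-dimethyl-3,4-dihydro-2H,8H-pyrano[3,2-g]chromen-2-one | COc1cc(O)cc(O[C@H]2CC(=O)Oc3cc4OC(C)(C)C=Cc4cc32)c1CC=C(C)C
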